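The product L reaches 17.1 % of the G charged by 8.00 d in the south-west run, while Z reads 8.3 % at 3.00 d and 8.2 % at 8.00 d.

| setting | south-west | larch | oak |
|---|---|---|---|
| G | 1 M | 1.0 M | 1.0 M |
| E | 1.3 equiv | 2.00 equiv | 2.00 equiv |
| D | 2 equiv | 2.00 equiv | 2.00 equiv |
| remark | run made earlier |  |  |
| time |  | 10 d | 15 d |

south-west run (percent of the G charged)

| time / d | Q / % | L / % | Z / % | J / % | G / % |
|---|---|---|---|---|---|
| 0.500 | 0 | 0 | 5.3 | 0.2 | 93.5 |
| 1.67 | 0.4 | 3.8 | 8.9 | 2.6 | 83.3 |
| 3.00 | 0.8 | 5.9 | 8.3 | 2.3 | 80.0 |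
| 4.00 | 2.2 | 9.9 | 7.4 | 2.5 | 78.8 |
| 6.00 | 1.8 | 12.6 | 7.6 | 4.1 | 75.7 |
| 8.00 | 5.2 | 17.1 | 8.2 | 4.7 | 71.0 |

(scatter of a reading: 1 percentage point)

- which of these there is most of at the end, counted by the G in it, larch (G / J / Q / L / Z)
- which of these there is most of at the end, counted by the G in it, oak (G / J / Q / L / Z)
- the largest of these amounts at the end, in percent of the G charged, larch
- the largest of these amounts at the end, in percent of the G charged, oak

- what was read earlier has a scatter of 1 percentage point, one standard deviation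
- no earlier run changes the charge of E; that part of a forecast is a guess

I count one E used and one D freed per exchange: two for J, 3 for Q and, as my assumption, one for L. In the south-west run that gives an exchange count of 21.2 % of the G charged at 3.00 d and 50.3 % at 8.00 d. From these I read 0.211 and 0.363, with mean 0.287, for W = cZ·cD/(cG·cE), the reaction quotient.

If oak keeps the south-west pace of exchange, which is my guess, its count at the end is 94.3 % of the G charged, so my estimate of cE/cD is 0.359 and of cZ/cG is 0.103. By this estimate Z ends less than G in oak. I set no figure of my own for G.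

The forecast says G at 52 % for larch and G at 41 % for oak, calling oak “a close call that slightly favours G”.

The simulation gives G at 53.5 % in larch and G at 46.8 % in oak, so the forecast's oak figure is 5.8 percentage points low.

    E → X (k = 7.40 × 10⁻⁹ s⁻¹)
    Z + E ⇌ D + J (K = 46.0, k = 1.30 × 10⁻⁶ M⁻¹ s⁻¹)
    G + E ⇌ D + Z (K = 0.360, k = 1.40 × 10⁻⁶ M⁻¹ s⁻¹)
    J + E ⇌ D + Q (K = 72.0, k = 1.50 × 10⁻⁶ M⁻¹ s⁻¹)
    Z ⇌ L (K = 9.00, k = 3.10 × 10⁻⁶ s⁻¹)

In oak, half of the turnover of G + E into D + Z up to 15 d is done by 2.70 d. At the end of oak Z stands at 5.38 % and has a half-life of 2.6 d by the forward step into L alone, while 55 % of the E charged is left. Oak ends at cZ/cG = 0.115 against my 0.103, which makes W 0.301 against the 0.287 read earlier.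

In the neighbour, oak with 1.20 equiv of D, the end cE/cD is 0.471, so W = 0.287 with the neighbour's 41.6 % of G gives Z = 5.62 %. The computed Z is 5.70 %.

All runs are calculated for substances that don't exist; noise was put on by code.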